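The route rests on making the trioxygenated aryl ring on C6 of the oxane (O1, C2 arylethyl, C4 acetoxy, C6 aryl) last, from a cyclobutenone and methoxyacetylene. The feature exploited is that C3′–OH and C5′–OMe of this ring are meta to each other and to C1′, the carbon bonded to C6. Heating cyclobutenone 22, which already carries the complete 2,6-cis oxane with its axial C4 silyloxy group, with alkyne 25 forms the C3′–C4′ and C5′–C6′ bonds and the benzene ring in one operation and delivers the two outer oxygens differentiated (phenol 30). C4′–OH follows by directed metalation between them.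

Key step: step 14

Remark: the target is read as (2S,4S,6S), with the C2 arylethyl and C6 aryl groups cis (both equatorial) and the C4 acetoxy group trans to both (axial). Primed locants belong to the aryl ring on C6. Shorthand in names: Ox = (2S,4S,6S)-6-{2-[4-(benzyloxy)-3-methoxyphenyl]ethyl}-4-[(tert-butyldimethylsilyl)oxy]oxan-2-yl. Compounds 3, 7, 14, 19, 23, benzyl chloromethyl ether and the ruthenium–BINAP catalyst are taken as commercial.

Step 1
Reactants: 1 3-(4-hydroxy-3-methoxyphenyl)propanoic acid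
Product: 2 3-[4-(benzyloxy)-3-methoxyphenyl]propanoic acid
Conditions: BnBr (1.2 equiv), NaOH (2.5 equiv), EtOH/H2O, reflux; then aq. HCl
Reagents that add atoms: benzyl bromide BrCc1ccccc1
Why: Williamson ether synthesis, in which the phenoxide is alkylated much faster than the carboxylate in aqueous ethanol and any benzyl ester formed is saponified by the excess hydroxide, so that acidification returns the free acid.

Step 2
Reactants: 2 3-[4-(benzyloxy)-3-methoxyphenyl]propanoic acid; 3 potassium ethyl malonate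
Product: 5 ethyl 5-[4-(benzyloxy)-3-methoxyphenyl]-3-oxopentanoate, via acyl imidazolide 4 (not isolated)
Conditions: 1,1′-carbonyldiimidazole, THF, rt; then 3, MgCl2, Et3N, THF/MeCN, rt → 50 °C; aq. HCl
Reagents that add atoms: none
Why: Masamune–Brooks homologation, in which acyl imidazolide 4 C-acylates the magnesium enolate of the malonate half-ester and the adduct loses CO2, giving the β-keto ester without self-condensation.

Step 3
Reactants: 5 ethyl 5-[4-(benzyloxy)-3-methoxyphenyl]-3-oxopentanoate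
Product: 6 ethyl (3S)-5-[4-(benzyloxy)-3-methoxyphenyl]-3-hydroxypentanoate
Conditions: RuCl2[(S)-BINAP] (0.5 mol %), H2 (10 bar), EtOH, 60 °C
Reagents that add atoms: none
Why: Noyori asymmetric hydrogenation of a β-keto ester, in which chelation of the keto ester to the (S)-BINAP–ruthenium hydride fixes the face of hydride transfer and should set C3 as S (the later C2 of the oxane), while the aryl benzyl ether is inert to this homogeneous catalyst.

Step 4
Reactants: 6 ethyl (3S)-5-[4-(benzyloxy)-3-methoxyphenyl]-3-hydroxypentanoate; 7 tert-butyl acetate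
Product: 8 tert-butyl (5S)-7-[4-(benzyloxy)-3-methoxyphenyl]-5-hydroxy-3-oxoheptanoate
Conditions: LDA (3.5 equiv), 7 (3.5 equiv), THF, −78 °C; then 6, −78 → −30 °C; aq. NH4Cl
Reagents that add atoms: none
Why: Crossed Claisen condensation, in which excess lithium enolate of 7 first deprotonates the hydroxyl and then acylates on the ethyl ester, the product being held as its enolate until work-up and the carbinol centre being untouched.

Step 5
Reactants: 8 tert-butyl (5S)-7-[4-(benzyloxy)-3-methoxyphenyl]-5-hydroxy-3-oxoheptanoate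
Product: 10 tert-butyl (3S,5S)-7-[4-(benzyloxy)-3-methoxyphenyl]-3,5-dihydroxyheptanoate, via boron chelate 9 (not isolated)
Conditions: Et2BOMe (1.1 equiv), THF/MeOH (4:1), −78 °C; NaBH4, −78 °C; AcOH; co-evaporation with MeOH
Reagents that add atoms: none
Why: Narasaka–Prasad reduction, in which boron chelate 9 locks hydroxyl and ketone in a half-chair and external hydride adds axially, which should set C3 as S, syn to the C5 hydroxyl.

Step 6
Reactants: 10 tert-butyl (3S,5S)-7-[4-(benzyloxy)-3-methoxyphenyl]-3,5-dihydroxyheptanoate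
Product: 12 (4S,6S)-6-{2-[4-(benzyloxy)-3-methoxyphenyl]ethyl}-4-hydroxyoxan-2-one, via dihydroxy acid 11 (not isolated)
Conditions: NaOH, MeOH/H2O, 45 °C; aq. HCl to pH 3, 0 °C; toluene, 90 °C (removal of water)
Reagents that add atoms: none
Why: Saponification followed by lactonisation of hydroxy acid 11 through the C5 hydroxyl (six-membered ring preferred over the β-lactone), which touches neither stereocentre and turns the syn diol into the trans-4,6-disubstituted lactone.

Step 7
Reactants: 12 (4S,6S)-6-{2-[4-(benzyloxy)-3-methoxyphenyl]ethyl}-4-hydroxyoxan-2-one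
Product: 13 (4S,6S)-6-{2-[4-(benzyloxy)-3-methoxyphenyl]ethyl}-4-[(tert-butyldimethylsilyl)oxy]oxan-2-one
Conditions: TBSCl, imidazole, DMF, rt
Reagents that add atoms: tert-butyldimethylsilyl chloride CC(C)(C)[Si](C)(C)Cl
Why: Silylation of a secondary alcohol under imidazole catalysis, mild enough not to cause β-elimination in the lactone.

Step 8
Reactants: 13 (4S,6S)-6-{2-[4-(benzyloxy)-3-methoxyphenyl]ethyl}-4-[(tert-butyldimethylsilyl)oxy]oxan-2-one; 14 trimethylsilylacetylene
Product: 15 (4S,6S)-6-{2-[4-(benzyloxy)-3-methoxyphenyl]ethyl}-4-[(tert-butyldimethylsilyl)oxy]-2-[(trimethylsilyl)ethynyl]oxan-2-ol (anomeric mixture)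
Conditions: 14 (1.3 equiv), n-BuLi (1.25 equiv), THF, −78 °C; then 13, −78 °C; AcOH/THF quench at −78 °C
Reagents that add atoms: none
Why: 1,2-Addition of a lithium acetylide to a δ-lactone, which stops at the lactol because the tetrahedral lithium alkoxide is stable at −78 °C and the weakly basic acetylide does not eliminate the β-silyloxy group.

Step 9
Reactants: 15 (4S,6S)-6-{2-[4-(benzyloxy)-3-methoxyphenyl]ethyl}-4-[(tert-butyldimethylsilyl)oxy]-2-[(trimethylsilyl)ethynyl]oxan-2-ol
Product: 17 (2S,4S,6S)-2-{2-[4-(benzyloxy)-3-methoxyphenyl]ethyl}-4-[(tert-butyldimethylsilyl)oxy]-6-[(trimethylsilyl)ethynyl]oxane, via oxocarbenium ion 16 (not isolated)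
Conditions: Et3SiH (5 equiv), BF3·OEt2 (2 equiv), CH2Cl2/MeCN, −78 → −40 °C
Reagents that add atoms: none
Why: Reductive deoxygenation of a lactol, in which ionisation gives oxocarbenium ion 16 and Et3SiH delivers hydride axially to the half-chair having the C2 arylethyl group pseudoequatorial and the C4 silyloxy group pseudoaxial, so that the alkynyl group on C6 ends equatorial and cis to C2.

Step 10
Reactants: 17 (2S,4S,6S)-2-{2-[4-(benzyloxy)-3-methoxyphenyl]ethyl}-4-[(tert-butyldimethylsilyl)oxy]-6-[(trimethylsilyl)ethynyl]oxane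
Product: 18 (2S,4S,6S)-2-{2-[4-(benzyloxy)-3-methoxyphenyl]ethyl}-4-[(tert-butyldimethylsilyl)oxy]-6-ethynyloxane
Conditions: K2CO3 (0.2 equiv), MeOH, rt
Reagents that add atoms: none
Why: Base-catalysed methanolysis of the alkynyl C–Si bond (protodesilylation), which is selective for the alkynylsilane and leaves the secondary silyl ether and the benzyl ether alone.

Step 11
Reactants: 18 (2S,4S,6S)-2-{2-[4-(benzyloxy)-3-methoxyphenyl]ethyl}-4-[(tert-butyldimethylsilyl)oxy]-6-ethynyloxane; 19 trichloroacetyl chloride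
Product: 20 4,4-dichloro-3-Ox-cyclobut-2-en-1-one
Conditions: 19 (2 equiv, slow addition), Zn–Cu couple (3 equiv), Et2O/DME, rt → 35 °C
Reagents that add atoms: none
Why: [2+2] cycloaddition of dichloroketene, made in the flask by zinc dechlorination of 19, to the terminal alkyne, in which the ketene carbonyl carbon bonds to the terminal alkyne carbon and so places the oxanyl group on C3 of the cyclobutenone, with DME tying up the zinc chloride.

Step 12
Reactants: 20 4,4-dichloro-3-Ox-cyclobut-2-en-1-one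
Product: 22 3-Ox-cyclobut-2-en-1-one, via monochlorocyclobutenone 21 (not isolated)
Conditions: Zn dust, AcOH, TMEDA, EtOH, 0 °C → rt
Reagents that add atoms: none
Why: Reductive dechlorination of an α,α-dichloro ketone with zinc in buffered acetic acid, which removes the two chlorine atoms one after the other far faster than it could reduce the enone or the allylic C6–O1 bond and does not move the double bond.

Step 13
Reactants: 23 chloroacetaldehyde dimethyl acetal
Product: 25 methoxyacetylene, via sodium methoxyethynide 24 (not isolated)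
Conditions: NaNH2 (3 equiv), liquid NH3, −33 °C; evaporation of NH3; cold sat. aq. NaCl, −20 °C; distillation (bp about 23 °C) into cold toluene
Reagents that add atoms: none
Why: Twofold base-induced elimination (loss of methanol, then of HCl) with sodium amide gives acetylide 24, which is protonated on aqueous quench so that the low-boiling ynol ether can be distilled off.

Step 14
Reactants: 22 3-Ox-cyclobut-2-en-1-one; 25 methoxyacetylene
Product: 30 3-methoxy-5-Ox-phenol, via vinylketene 26 (not isolated), via 4-alkenylcyclobutenone 27 (not isolated), via dienylketene 28 (not isolated), via cyclohexadienone 29 (not isolated)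
Conditions: 25 (3 equiv), toluene, sealed tube, 80 °C, 16 h
Reagents that add atoms: none
Why: Danheiser benzannulation, known for 3-substituted cyclobutenones and alkoxyacetylenes: thermal 4π electrocyclic opening of 22 gives vinylketene 26, whose ketene C=C adds to the ynol ether in a [2+2] cycloaddition to give 4-alkenylcyclobutenone 27. A second 4π opening gives dienylketene 28, and the benzene ring closes by thermal disrotatory 6π electrocyclisation (the C2′–C3′ bond, joining the former CH2 and C=O carbons of the cyclobutenone) to dienone 29, which tautomerises to phenol 30. The two new skeletal bonds are C3′–C4′ (ketene carbonyl carbon to the unsubstituted alkyne carbon) and C5′–C6′ (ketene α-carbon to the methoxy-bearing alkyne carbon). No stereocentre is formed, and C2, C4 and C6 of the oxane are not touched because the conditions are neutral and no intermediate is enolised towards C6. The selectivity needed is the regiochemistry of the [2+2] step, and the polarisation of the ynol ether (nucleophilic CH carbon attacking the electrophilic ketene carbon) secures it, so that OMe ends on C5′, meta to the C3′ hydroxyl and to C1′. An excess of the volatile alkyne in a sealed vessel should let the cycloaddition outrun acylation of the product phenol by the ketene intermediates.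

Step 15
Reactants: 30 3-methoxy-5-Ox-phenol
Product: 31 1-[(benzyloxy)methoxy]-3-methoxy-5-Ox-benzene
Conditions: benzyl chloromethyl ether, iPr2NEt, Bu4NI (cat.), CH2Cl2, 0 → 40 °C
Reagents that add atoms: benzyl chloromethyl ether ClCOCc1ccccc1
Why: O-Alkylation of the phenol with an α-chloro ether, which installs a benzyloxymethyl acetal that directs the metalation of step 16 and later leaves in the same hydrogenolysis as the benzyl ethers.

Step 16
Reactants: 31 1-[(benzyloxy)methoxy]-3-methoxy-5-Ox-benzene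
Product: 34 2-[(benzyloxy)methoxy]-6-methoxy-4-Ox-phenol, via aryllithium 32 (not isolated), via dimethyl arylboronate 33 (not isolated)
Conditions: n-BuLi (1.3 equiv), THF, −20 → 0 °C; B(OMe)3, −78 °C → rt; AcOH, 30% H2O2, 0 °C → rt
Reagents that add atoms: hydrogen peroxide OO
Why: Directed ortho-metalation, in which n-BuLi held by the acetal oxygens removes the C4′ proton, the only one flanked by two oxygen substituents, and aryllithium 32 is borylated to 33 and oxidised to the phenol by 1,2-aryl shift from boron to oxygen.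

Step 17
Reactants: 34 2-[(benzyloxy)methoxy]-6-methoxy-4-Ox-phenol
Product: 35 2-(benzyloxy)-1-[(benzyloxy)methoxy]-3-methoxy-5-Ox-benzene
Conditions: BnBr, K2CO3, DMF, 50 °C
Reagents that add atoms: benzyl bromide BrCc1ccccc1
Why: Williamson benzylation of the only free phenol with a mild base, under which the silyl ether and the acetal are stable.

Step 18
Reactants: 35 2-(benzyloxy)-1-[(benzyloxy)methoxy]-3-methoxy-5-Ox-benzene
Product: 36 (2S,4S,6S)-2-{4-(benzyloxy)-3-[(benzyloxy)methoxy]-5-methoxyphenyl}-6-{2-[4-(benzyloxy)-3-methoxyphenyl]ethyl}oxan-4-ol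
Conditions: TBAF, THF, 0 °C → rt
Reagents that add atoms: none
Why: Fluoride cleavage of the silyl ether, driven by the strong Si–F bond, which leaves the benzyl and benzyloxymethyl ethers intact and keeps the C4 configuration because the C–O bond is not broken.

Step 19
Reactants: 36 (2S,4S,6S)-2-{4-(benzyloxy)-3-[(benzyloxy)methoxy]-5-methoxyphenyl}-6-{2-[4-(benzyloxy)-3-methoxyphenyl]ethyl}oxan-4-ol
Product: 37 (2S,4S,6S)-2-{4-(benzyloxy)-3-[(benzyloxy)methoxy]-5-methoxyphenyl}-6-{2-[4-(benzyloxy)-3-methoxyphenyl]ethyl}oxan-4-yl acetate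
Conditions: Ac2O, pyridine, DMAP (cat.), CH2Cl2, rt
Reagents that add atoms: acetic anhydride CC(=O)OC(C)=O
Why: DMAP-catalysed acylation of the axial secondary alcohol with retention, at a stage where no other hydroxyl is free.

Step 20
Reactants: 37 (2S,4S,6S)-2-{4-(benzyloxy)-3-[(benzyloxy)methoxy]-5-methoxyphenyl}-6-{2-[4-(benzyloxy)-3-methoxyphenyl]ethyl}oxan-4-yl acetate
Product: 38 (2S,4S,6S)-2-(3,4-dihydroxy-5-methoxyphenyl)-6-[2-(4-hydroxy-3-methoxyphenyl)ethyl]oxan-4-yl acetate
Conditions: H2 (1 atm), Pd/C (10%), degassed EtOAc/EtOH, rt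
Reagents that add atoms: none
Why: Catalytic hydrogenolysis, which cleaves the two aryl benzyl ethers and the benzyloxymethyl ether (the hemiacetal left behind loses formaldehyde) under neutral conditions that spare the acetate and, at one atmosphere in ethyl acetate, the benzylic C6–O1 bond of the oxane.

Compound list
1 | 3-(4-hydroxy-3-methoxyphenyl)propanoic acid | COc1cc(CCC(=O)O)ccc1O | starting material
2 | 3-[4-(benzyloxy)-3-methoxyphenyl]propanoic acid | COc1cc(CCC(=O)O)ccc1OCc1ccccc1 | intermediate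
3 | potassium ethyl malonate | CCOC(=O)CC(=O)[O-].[K+] | starting material
4 | 1-{3-[4-(benzyloxy)-3-methoxyphenyl]propanoyl}imidazole | COc1cc(CCC(=O)n2ccnc2)ccc1OCc1ccccc1 | intermediate (not isolated)
5 | ethyl 5-[4-(benzyloxy)-3-methoxyphenyl]-3-oxopentanoate | CCOC(=O)CC(=O)CCc1ccc(OCc2ccccc2)c(OC)c1 | intermediate
6 | ethyl (3S)-5-[4-(benzyloxy)-3-methoxyphenyl]-3-hydroxypentanoate | COc1cc(CC[C@H](O)CC(=O)OCC)ccc1OCc1ccccc1 | intermediate
7 | tert-butyl acetate | CC(=O)OC(C)(C)C | starting material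
8 | tert-butyl (5S)-7-[4-(benzyloxy)-3-methoxyphenyl]-5-hydroxy-3-oxoheptanoate | COc1cc(CC[C@H](O)CC(=O)CC(=O)OC(C)(C)C)ccc1OCc1ccccc1 | intermediate
9 | diethylboron chelate of 8 (O5-diethylboryl, boron coordinated by the C3 carbonyl oxygen) | COc1cc(CC[C@H](OB(CC)CC)CC(=O)CC(=O)OC(C)(C)C)ccc1OCc1ccccc1 | intermediate (not isolated)
10 | tert-butyl (3S,5S)-7-[4-(benzyloxy)-3-methoxyphenyl]-3,5-dihydroxyheptanoate | COc1cc(CC[C@H](O)C[C@H](O)CC(=O)OC(C)(C)C)ccc1OCc1ccccc1 | intermediate
11 | (3S,5S)-7-[4-(benzyloxy)-3-methoxyphenyl]-3,5-dihydroxyheptanoic acid | COc1cc(CC[C@H](O)C[C@H](O)CC(=O)O)ccc1OCc1ccccc1 | intermediate (not isolated)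
12 | (4S,6S)-6-{2-[4-(benzyloxy)-3-methoxyphenyl]ethyl}-4-hydroxyoxan-2-one (4,6-trans) | COc1cc(CC[C@H]2C[C@H](O)CC(=O)O2)ccc1OCc1ccccc1 | intermediate
13 | (4S,6S)-6-{2-[4-(benzyloxy)-3-methoxyphenyl]ethyl}-4-[(tert-butyldimethylsilyl)oxy]oxan-2-one | COc1cc(CC[C@H]2C[C@H](O[Si](C)(C)C(C)(C)C)CC(=O)O2)ccc1OCc1ccccc1 | intermediate
14 | trimethylsilylacetylene | C[Si](C)(C)C#C | starting material
15 | (4S,6S)-6-{2-[4-(benzyloxy)-3-methoxyphenyl]ethyl}-4-[(tert-butyldimethylsilyl)oxy]-2-[(trimethylsilyl)ethynyl]oxan-2-ol (anomeric mixture) | COc1cc(CC[C@H]2C[C@H](O[Si](C)(C)C(C)(C)C)CC(O)(C#C[Si](C)(C)C)O2)ccc1OCc1ccccc1 | intermediate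
16 | oxocarbenium ion from 15 (C=O+ between the alkynyl carbon and O1; cation) | COc1cc(CC[C@H]2C[C@H](O[Si](C)(C)C(C)(C)C)CC(C#C[Si](C)(C)C)=[O+]2)ccc1OCc1ccccc1 | intermediate (not isolated)
17 | (2S,4S,6S)-2-{2-[4-(benzyloxy)-3-methoxyphenyl]ethyl}-4-[(tert-butyldimethylsilyl)oxy]-6-[(trimethylsilyl)ethynyl]oxane (2,6-cis, silyloxy axial) | COc1cc(CC[C@H]2C[C@H](O[Si](C)(C)C(C)(C)C)C[C@@H](C#C[Si](C)(C)C)O2)ccc1OCc1ccccc1 | intermediate
18 | (2S,4S,6S)-2-{2-[4-(benzyloxy)-3-methoxyphenyl]ethyl}-4-[(tert-butyldimethylsilyl)oxy]-6-ethynyloxane | COc1cc(CC[C@H]2C[C@H](O[Si](C)(C)C(C)(C)C)C[C@@H](C#C)O2)ccc1OCc1ccccc1 | intermediate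
19 | trichloroacetyl chloride | O=C(Cl)C(Cl)(Cl)Cl | starting material
20 | 4,4-dichloro-3-Ox-cyclobut-2-en-1-one | COc1cc(CC[C@H]2C[C@H](O[Si](C)(C)C(C)(C)C)C[C@@H](C3=CC(=O)C3(Cl)Cl)O2)ccc1OCc1ccccc1 | intermediate
21 | 4-chloro-3-Ox-cyclobut-2-en-1-one (both epimers at the chlorinated carbon) | COc1cc(CC[C@H]2C[C@H](O[Si](C)(C)C(C)(C)C)C[C@@H](C3=CC(=O)C3Cl)O2)ccc1OCc1ccccc1 | intermediate (not isolated)
22 | 3-Ox-cyclobut-2-en-1-one, i.e. 3-[(2S,4S,6S)-6-{2-[4-(benzyloxy)-3-methoxyphenyl]ethyl}-4-[(tert-butyldimethylsilyl)oxy]oxan-2-yl]cyclobut-2-en-1-one | COc1cc(CC[C@H]2C[C@H](O[Si](C)(C)C(C)(C)C)C[C@@H](C3=CC(=O)C3)O2)ccc1OCc1ccccc1 | intermediate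
23 | chloroacetaldehyde dimethyl acetal | COC(CCl)OC | starting material
24 | sodium methoxyethynide | [Na+].[C-]#COC | intermediate (not isolated)
25 | methoxyacetylene | COC#C | intermediate
26 | 3-Ox-buta-1,3-dien-1-one (vinylketene) | COc1cc(CC[C@H]2C[C@H](O[Si](C)(C)C(C)(C)C)C[C@@H](C(=C)C=C=O)O2)ccc1OCc1ccccc1 | intermediate (not isolated)
27 | 3-methoxy-4-(1-Ox-ethenyl)cyclobut-2-en-1-one (both epimers at C4 of the four-membered ring) | COc1cc(CC[C@H]2C[C@H](O[Si](C)(C)C(C)(C)C)C[C@@H](C(=C)C3C(=O)C=C3OC)O2)ccc1OCc1ccccc1 | intermediate (not isolated)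
28 | 3-methoxy-5-Ox-hexa-1,3,5-trien-1-one (dienylketene, ketene carbon and C5 cis on the central double bond) | COc1cc(CC[C@H]2C[C@H](O[Si](C)(C)C(C)(C)C)C[C@@H](C(=C)/C=C(OC)\C=C=O)O2)ccc1OCc1ccccc1 | intermediate (not isolated)
29 | 3-methoxy-5-Ox-cyclohexa-2,4-dien-1-one | COc1cc(CC[C@H]2C[C@H](O[Si](C)(C)C(C)(C)C)C[C@@H](C3=CC(OC)=CC(=O)C3)O2)ccc1OCc1ccccc1 | intermediate (not isolated)
30 | 3-methoxy-5-Ox-phenol, i.e. 3-[(2S,4S,6S)-6-{2-[4-(benzyloxy)-3-methoxyphenyl]ethyl}-4-[(tert-butyldimethylsilyl)oxy]oxan-2-yl]-5-methoxyphenol | COc1cc(CC[C@H]2C[C@H](O[Si](C)(C)C(C)(C)C)C[C@@H](c3cc(O)cc(OC)c3)O2)ccc1OCc1ccccc1 | intermediate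
31 | 1-[(benzyloxy)methoxy]-3-methoxy-5-Ox-benzene | COc1cc(CC[C@H]2C[C@H](O[Si](C)(C)C(C)(C)C)C[C@@H](c3cc(OCOCc4ccccc4)cc(OC)c3)O2)ccc1OCc1ccccc1 | intermediate
32 | {2-[(benzyloxy)methoxy]-6-methoxy-4-Ox-phenyl}lithium | COc1cc(CC[C@H]2C[C@H](O[Si](C)(C)C(C)(C)C)C[C@@H](c3cc(OCOCc4ccccc4)c([Li])c(OC)c3)O2)ccc1OCc1ccccc1 | intermediate (not isolated)
33 | dimethyl {2-[(benzyloxy)methoxy]-6-methoxy-4-Ox-phenyl}boronate | COc1cc(CC[C@H]2C[C@H](O[Si](C)(C)C(C)(C)C)C[C@@H](c3cc(OCOCc4ccccc4)c(B(OC)OC)c(OC)c3)O2)ccc1OCc1ccccc1 | intermediate (not isolated)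
34 | 2-[(benzyloxy)methoxy]-6-methoxy-4-Ox-phenol | COc1cc(CC[C@H]2C[C@H](O[Si](C)(C)C(C)(C)C)C[C@@H](c3cc(OCOCc4ccccc4)c(O)c(OC)c3)O2)ccc1OCc1ccccc1 | intermediate
35 | 2-(benzyloxy)-1-[(benzyloxy)methoxy]-3-methoxy-5-Ox-benzene | COc1cc(CC[C@H]2C[C@H](O[Si](C)(C)C(C)(C)C)C[C@@H](c3cc(OCOCc4ccccc4)c(OCc4ccccc4)c(OC)c3)O2)ccc1OCc1ccccc1 | intermediate
36 | (2S,4S,6S)-2-{4-(benzyloxy)-3-[(benzyloxy)methoxy]-5-methoxyphenyl}-6-{2-[4-(benzyloxy)-3-methoxyphenyl]ethyl}oxan-4-ol | COc1cc(CC[C@H]2C[C@H](O)C[C@@H](c3cc(OCOCc4ccccc4)c(OCc4ccccc4)c(OC)c3)O2)ccc1OCc1ccccc1 | intermediate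
37 | (2S,4S,6S)-2-{4-(benzyloxy)-3-[(benzyloxy)methoxy]-5-methoxyphenyl}-6-{2-[4-(benzyloxy)-3-methoxyphenyl]ethyl}oxan-4-yl acetate | COc1cc(CC[C@H]2C[C@H](OC(C)=O)C[C@@H](c3cc(OCOCc4ccccc4)c(OCc4ccccc4)c(OC)c3)O2)ccc1OCc1ccccc1 | intermediate
38 | (2S,4S,6S)-2-(3,4-dihydroxy-5-methoxyphenyl)-6-[2-(4-hydroxy-3-methoxyphenyl)ethyl]oxan-4-yl acetate | COc1cc(CC[C@H]2C[C@H](OC(C)=O)C[C@@H](c3cc(O)c(O)c(OC)c3)O2)ccc1O | target

Total step count: 20. Longest linear sequence: 19 steps (steps 1–12 and 14–20); step 13 prepares the alkyne on a one-step side branch.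

Steps most likely to fail

Step 14. The ketene intermediates may be intercepted before ring closure (acylation of the phenol already formed, ketene oligomerisation), and the volatile ynol ether may polymerise or escape at 80 °C, so that the cyclobutenone is consumed without arene formation. The fallback brings the aryl ring in preformed; it sets out from lactone 13 and comes back to the route at target 38. Commercial 5-bromo-2-hydroxy-3-methoxybenzaldehyde would be taken by Dakin oxidation (H2O2, NaOH) to 5-bromo-3-methoxybenzene-1,2-diol F1 and benzylated (BnBr, K2CO3, DMF) to 1,2-bis(benzyloxy)-5-bromo-3-methoxybenzene F2. Bromine–lithium exchange (n-BuLi, THF, −78 °C) would give [3,4-bis(benzyloxy)-5-methoxyphenyl]lithium F3, which adds to 13 to give aryl lactol F4. Reduction with Et3SiH and BF3·OEt2 (axial hydride delivery as in step 9) should give 2,6-cis aryl oxane F5. TBAF would then give alcohol F6, Ac2O/pyridine/DMAP would give acetate F7, and hydrogenolysis (H2, Pd/C) would give 38.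

Step 11. The alkyne is deactivated inductively by the neighbouring ring oxygen, so cycloaddition may be slow enough for dichloroketene to oligomerise and for the zinc chloride formed to start cleaving the silyl ether. The fallback uses a keteniminium [2+2] cycloaddition; it sets out from alkyne 18 and comes back at cyclobutenone 22, so that step 12 is skipped. N,N-Dimethylacetamide, Tf2O and 2,4,6-collidine in 1,2-dichloroethane would give N,N-dimethylketeniminium triflate F8, a much stronger electrophile than dichloroketene, which should add to 18 at reflux to give cyclobuteniminium triflate F9; hydrolysis with aqueous NaHCO3 would give 22.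

Step 16. Deprotonation at the benzylic methylene groups of the benzyl and benzyloxymethyl ethers (followed by Wittig rearrangement) may compete with ring metalation, and the hindered boronate may lose boron by protonation before it is oxidised. The fallback uses a stronger directing group at lower temperature; it sets out from phenol 30 and comes back at benzyl ether 35. Et2NCOCl and NaH in THF would give aryl N,N-diethylcarbamate F10; s-BuLi/TMEDA in THF at −78 °C should lithiate C4′ within minutes, at a temperature where benzylic deprotonation is slow, to give aryllithium F11. Trapping with B(OMe)3 would give dimethyl boronate F12 and AcOH/H2O2 would give hydroxy carbamate F13. Benzylation (BnBr, K2CO3, DMF) would give benzyl ether carbamate F14, LiAlH4 (THF, 0 °C) would remove the carbamoyl group to give phenol F15, and benzyl chloromethyl ether with iPr2NEt would give 35.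

Further compounds
F1 | step 14 | 5-bromo-3-methoxybenzene-1,2-diol | COc1cc(Br)cc(O)c1O
F2 | step 14 | 1,2-bis(benzyloxy)-5-bromo-3-methoxybenzene | COc1cc(Br)cc(OCc2ccccc2)c1OCc1ccccc1
F3 | step 14 | [3,4-bis(benzyloxy)-5-methoxyphenyl]lithium | [Li]c1cc(OC)c(OCc2ccccc2)c(OCc2ccccc2)c1
F4 | step 14 | (4S,6S)-2-[3,4-bis(benzyloxy)-5-methoxyphenyl]-6-{2-[4-(benzyloxy)-3-methoxyphenyl]ethyl}-4-[(tert-butyldimethylsilyl)oxy]oxan-2-ol (anomeric mixture) | COc1cc(CC[C@H]2C[C@H](O[Si](C)(C)C(C)(C)C)CC(O)(c3cc(OCc4ccccc4)c(OCc4ccccc4)c(OC)c3)O2)ccc1OCc1ccccc1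
F5 | step 14 | 1,2-bis(benzyloxy)-3-methoxy-5-Ox-benzene | COc1cc(CC[C@H]2C[C@H](O[Si](C)(C)C(C)(C)C)C[C@@H](c3cc(OCc4ccccc4)c(OCc4ccccc4)c(OC)c3)O2)ccc1OCc1ccccc1
F6 | step 14 | (2S,4S,6S)-2-[3,4-bis(benzyloxy)-5-methoxyphenyl]-6-{2-[4-(benzyloxy)-3-methoxyphenyl]ethyl}oxan-4-ol | COc1cc(CC[C@H]2C[C@H](O)C[C@@H](c3cc(OCc4ccccc4)c(OCc4ccccc4)c(OC)c3)O2)ccc1OCc1ccccc1
F7 | step 14 | (2S,4S,6S)-2-[3,4-bis(benzyloxy)-5-methoxyphenyl]-6-{2-[4-(benzyloxy)-3-methoxyphenyl]ethyl}oxan-4-yl acetate | COc1cc(CC[C@H]2C[C@H](OC(C)=O)C[C@@H](c3cc(OCc4ccccc4)c(OCc4ccccc4)c(OC)c3)O2)ccc1OCc1ccccc1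
F8 | step 11 | N,N-dimethylketeniminium trifluoromethanesulfonate | C=C=[N+](C)C.[O-]S(=O)(=O)C(F)(F)F
F9 | step 11 | N,N-dimethyl-3-Ox-cyclobut-2-en-1-iminium trifluoromethanesulfonate | COc1cc(CC[C@H]2C[C@H](O[Si](C)(C)C(C)(C)C)C[C@@H](C3=CC(=[N+](C)C)C3)O2)ccc1OCc1ccccc1.[O-]S(=O)(=O)C(F)(F)F
F10 | step 16 | 3-methoxy-5-Ox-phenyl N,N-diethylcarbamate | COc1cc(CC[C@H]2C[C@H](O[Si](C)(C)C(C)(C)C)C[C@@H](c3cc(OC(=O)N(CC)CC)cc(OC)c3)O2)ccc1OCc1ccccc1
F11 | step 16 | {2-[(diethylcarbamoyl)oxy]-6-methoxy-4-Ox-phenyl}lithium | COc1cc(CC[C@H]2C[C@H](O[Si](C)(C)C(C)(C)C)C[C@@H](c3cc(OC(=O)N(CC)CC)c([Li])c(OC)c3)O2)ccc1OCc1ccccc1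
F12 | step 16 | dimethyl {2-[(diethylcarbamoyl)oxy]-6-methoxy-4-Ox-phenyl}boronate | COc1cc(CC[C@H]2C[C@H](O[Si](C)(C)C(C)(C)C)C[C@@H](c3cc(OC(=O)N(CC)CC)c(B(OC)OC)c(OC)c3)O2)ccc1OCc1ccccc1
F13 | step 16 | 2-hydroxy-3-methoxy-5-Ox-phenyl N,N-diethylcarbamate | COc1cc(CC[C@H]2C[C@H](O[Si](C)(C)C(C)(C)C)C[C@@H](c3cc(OC(=O)N(CC)CC)c(O)c(OC)c3)O2)ccc1OCc1ccccc1
F14 | step 16 | 2-(benzyloxy)-3-methoxy-5-Ox-phenyl N,N-diethylcarbamate | COc1cc(CC[C@H]2C[C@H](O[Si](C)(C)C(C)(C)C)C[C@@H](c3cc(OC(=O)N(CC)CC)c(OCc4ccccc4)c(OC)c3)O2)ccc1OCc1ccccc1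
F15 | step 16 | 2-(benzyloxy)-3-methoxy-5-Ox-phenol | COc1cc(CC[C@H]2C[C@H](O[Si](C)(C)C(C)(C)C)C[C@@H](c3cc(O)c(OCc4ccccc4)c(OC)c3)O2)ccc1OCc1ccccc1
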